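**Retrosynthetic overview**
- Arzanol is cut at the CH2 bridge between C3 of the pyrone ring and C1' of the benzene ring, giving 3-prenylphloracetophenone 18, 6-ethyl-4-hydroxy-5-methyl-2-pyrone 22 and a one-carbon iminium electrophile 23.
- The strategy rests on the benzene ring: the acetyl group on C5' and the hydroxyl on C6' sit on neighbouring carbons, flanked by the oxygen on C4' and by unsubstituted C1'-H. This pair equals acetic acid added across a C5'-C6' aryne, so the C5'-C(=O) and C6'-O bonds are made together from silyl triflate 12.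
- Triflate 12 comes from phloroglucinol: mono-TIPS ether, bis-MOM ether, lithiation/prenylation between the MOM ethers, desilylation, ortho-bromination, then O-silylation/retro-Brook/triflation.
- Ring order: the benzene ring is bought; only the pyrone ring is built (3-pentanone silyl enol ether plus malonyl dichloride), and it is joined to the finished arene in the last step. The target has no stereocenter.

Key step: step 7

Remark: C1'-C6' denote the benzene ring of arzanol (C1' carries the CH2 bridge, C3' the prenyl group, C5' the acetyl group) and C3 the pyrone carbon at the bridge. Silyl enol ether 20 is taken as a mixture of double-bond isomers, both of which lead to 22.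

**Route**

Step 1
Reactants: 1 phloroglucinol
Product: 2 5-(triisopropylsilyloxy)benzene-1,3-diol
Conditions: TIPSCl (1.0 equiv), imidazole, DMF, 0 °C to rt; 1 in threefold excess
Reagents that add atoms: chlorotriisopropylsilane (TIPSCl), CC(C)[Si](Cl)(C(C)C)C(C)C
Why: Silyl ether formation on one of three equivalent phenols; with the triol in excess the reaction should stop largely at the mono-ether, and unreacted 1 is removed by aqueous extraction.

Step 2
Reactants: 2 5-(triisopropylsilyloxy)benzene-1,3-diol
Product: 3 [3,5-bis(methoxymethoxy)phenoxy]triisopropylsilane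
Conditions: MOMCl (2.5 equiv), iPr2NEt, CH2Cl2, 0 °C to rt
Reagents that add atoms: chloromethyl methyl ether (MOMCl), COCCl
Why: Williamson-type O-alkylation of the two remaining phenols with MOMCl under amine base, conditions that leave the aryl TIPS ether untouched.

Step 3
Reactants: 3 [3,5-bis(methoxymethoxy)phenoxy]triisopropylsilane; 4 prenyl bromide (1-bromo-3-methylbut-2-ene)
Product: 6 [3,5-bis(methoxymethoxy)-4-(3-methylbut-2-enyl)phenoxy]triisopropylsilane, via 2,6-bis(methoxymethoxy)-4-(triisopropylsilyloxy)phenyllithium 5 (not isolated)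
Conditions: n-BuLi, THF, 0 °C; then CuI (10 mol %), 4, -78 °C to rt
Reagents that add atoms: none
Why: Directed ortho-metalation at the C-H flanked by both MOM ethers (cooperative chelation, while the bulky OTIPS group directs poorly) followed by SN2 alkylation of the aryllithium at the primary carbon of prenyl bromide, with catalytic CuI to suppress halogen-lithium exchange.

Step 4
Reactants: 6 [3,5-bis(methoxymethoxy)-4-(3-methylbut-2-enyl)phenoxy]triisopropylsilane
Product: 7 3,5-bis(methoxymethoxy)-4-(3-methylbut-2-enyl)phenol
Conditions: Bu4NF, THF, 0 °C; aqueous work-up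
Reagents that add atoms: none
Why: Fluoride-induced cleavage of the aryl silyl ether (Si-F bond formation), which touches neither the MOM acetals nor the alkene.

Step 5
Reactants: 7 3,5-bis(methoxymethoxy)-4-(3-methylbut-2-enyl)phenol
Product: 8 2-bromo-3,5-bis(methoxymethoxy)-4-(3-methylbut-2-enyl)phenol
Conditions: NBS (1.0 equiv), CH2Cl2, -78 °C
Reagents that add atoms: N-bromosuccinimide (NBS), O=C1CCC(=O)N1Br
Why: Electrophilic aromatic bromination of a strongly activated phenol, in which only the two equivalent ortho positions are open (para carries the prenyl group) and the phenol ring should outcompete the trisubstituted alkene for one equivalent of NBS at -78 °C.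

Step 6
Reactants: 8 2-bromo-3,5-bis(methoxymethoxy)-4-(3-methylbut-2-enyl)phenol
Product: 12 3,5-bis(methoxymethoxy)-4-(3-methylbut-2-enyl)-2-(trimethylsilyl)phenyl trifluoromethanesulfonate, via 2-bromoaryl trimethylsilyl ether 9 (not isolated), via 2-lithioaryl trimethylsilyl ether 10 (not isolated), via lithium 2-(trimethylsilyl)phenoxide 11 (not isolated)
Conditions: HMDS, THF, 65 °C, then evaporate; n-BuLi, THF, -78 °C; Tf2O, -78 °C to 0 °C
Reagents that add atoms: hexamethyldisilazane (HMDS), C[Si](C)(C)N[Si](C)(C)C; trifluoromethanesulfonic anhydride (Tf2O), O=S(=O)(OS(=O)(=O)C(F)(F)F)C(F)(F)F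
Why: The standard three-stage entry to 2-silylaryl triflates: O-silylation with HMDS, bromine-lithium exchange, retro-Brook rearrangement (anionic O-to-C silyl shift to the neighbouring carbanion) and O-triflation of the resulting phenoxide at low temperature.

Step 7
Reactants: 12 3,5-bis(methoxymethoxy)-4-(3-methylbut-2-enyl)-2-(trimethylsilyl)phenyl trifluoromethanesulfonate; 13 acetic acid
Product: 17 2-hydroxy-4,6-bis(methoxymethoxy)-5-(3-methylbut-2-enyl)acetophenone, via 3,5-bis(methoxymethoxy)-4-prenylbenzyne 14 (not isolated), via cesium 2-acetoxyaryl anion 15 (not isolated), via cesium benzoxete alkoxide 16 (not isolated)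
Conditions: AcOH (1.2 equiv), CsF (4 equiv), THF, 125 °C, sealed tube
Reagents that add atoms: none
Why: Fluoride should attack silicon and expel triflate from the neighbouring carbon to give aryne 14 (C5'-C6'), and cesium acetate should add through oxygen to C6' to give aryl anion 15 at C5'. The carbanion attacks the adjacent ester carbonyl to form the four-membered alkoxide 16, whose ring C-O bond breaks to leave the ortho-acetyl phenoxide, protonated to 17 (an anionic-Fries-like O-to-C acyl shift). The closest known reaction type is the formal insertion of arynes from 2-silylaryl triflates into the C-O bond of carboxylic acids to give ortho-hydroxyaryl ketones. No ring is retained in the product and no stereocenter is formed. The step needs regioselectivity, which the inductively withdrawing OMOM group on C4' should secure by distorting the aryne so that the nucleophile enters the distal C6' (charge developing at C5' next to oxygen), while C6' has only the C1'-H on its other flank. It also needs the acyl shift to outrun protonation of 15, which is why high temperature and only a slight excess of acid are used; the prenyl group on C3' cannot reach the aryne for an intramolecular ene reaction.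

Step 8
Reactants: 17 2-hydroxy-4,6-bis(methoxymethoxy)-5-(3-methylbut-2-enyl)acetophenone
Product: 18 1-[2,4,6-trihydroxy-3-(3-methylbut-2-enyl)phenyl]ethanone (3-prenylphloracetophenone)
Conditions: HCl (2 M) in MeOH, rt
Reagents that add atoms: none
Why: Acid-catalysed methanolysis of the two aryl MOM acetals, which at room temperature should be much faster than acid-induced cyclization of the ortho-prenylphenol to a chroman or addition of HCl to the alkene.

Step 9
Reactants: 19 3-pentanone
Product: 20 trimethyl(pent-2-en-3-yloxy)silane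
Conditions: TMSOTf, Et3N, CH2Cl2, 0 °C
Reagents that add atoms: trimethylsilyl trifluoromethanesulfonate (TMSOTf), C[Si](C)(C)OS(=O)(=O)C(F)(F)F
Why: Soft enolization and O-silylation of a symmetrical ketone with TMSOTf/Et3N (silyl enol ether formation), so that no regiochemical question arises.

Step 10
Reactants: 20 trimethyl(pent-2-en-3-yloxy)silane; 21 malonyl dichloride
Product: 22 6-ethyl-4-hydroxy-5-methyl-2H-pyran-2-one
Conditions: Et2O, -78 °C to rt
Reagents that add atoms: none
Why: Pyrone synthesis from a silyl enol ether and malonyl dichloride (Effenberger pyrone synthesis): C-acylation at the enol carbon gives a 3,5-dioxoacyl chloride whose ketone enol oxygen is acylated intramolecularly by the second acid chloride to close the lactone, which enolizes to the 4-hydroxy-2-pyrone.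

Step 11
Reactants: 22 6-ethyl-4-hydroxy-5-methyl-2H-pyran-2-one; 23 Eschenmoser's salt (N,N-dimethylmethyleneiminium iodide); 18 3-prenylphloracetophenone
Product: 26 arzanol, via pyrone Mannich base hydroiodide 24 (not isolated), via 3-methylidenepyran-2,4-dione 25 (not isolated)
Conditions: 22, 23 (1.0 equiv), MeCN, rt; then 18 (1.2 equiv), 50 °C
Reagents that add atoms: none
Why: Mannich reaction at the nucleophilic C3 of the 4-hydroxy-2-pyrone gives 24, which loses dimethylamine to the quinone-methide-like enedione 25, and the only unsubstituted carbon (C1') of the electron-rich acylphloroglucinol 18 adds to it in a Friedel-Crafts-type conjugate addition; consuming 22 with the iminium salt before 18 is added should limit symmetrical pyrone dimers.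

**Compound list**

1 | phloroglucinol | Oc1cc(O)cc(O)c1 | starting material
2 | 5-(triisopropylsilyloxy)benzene-1,3-diol | CC(C)[Si](Oc1cc(O)cc(O)c1)(C(C)C)C(C)C | intermediate
3 | [3,5-bis(methoxymethoxy)phenoxy]triisopropylsilane | COCOc1cc(OCOC)cc(O[Si](C(C)C)(C(C)C)C(C)C)c1 | intermediate
4 | prenyl bromide (1-bromo-3-methylbut-2-ene) | CC(C)=CCBr | starting material
5 | [2,6-bis(methoxymethoxy)-4-(triisopropylsilyloxy)phenyl]lithium | [Li]c1c(OCOC)cc(O[Si](C(C)C)(C(C)C)C(C)C)cc1OCOC | intermediate
6 | [3,5-bis(methoxymethoxy)-4-(3-methylbut-2-enyl)phenoxy]triisopropylsilane | COCOc1cc(O[Si](C(C)C)(C(C)C)C(C)C)cc(OCOC)c1CC=C(C)C | intermediate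
7 | 3,5-bis(methoxymethoxy)-4-(3-methylbut-2-enyl)phenol | COCOc1cc(O)cc(OCOC)c1CC=C(C)C | intermediate
8 | 2-bromo-3,5-bis(methoxymethoxy)-4-(3-methylbut-2-enyl)phenol | COCOc1cc(O)c(Br)c(OCOC)c1CC=C(C)C | intermediate
9 | [2-bromo-3,5-bis(methoxymethoxy)-4-(3-methylbut-2-enyl)phenoxy]trimethylsilane | COCOc1cc(O[Si](C)(C)C)c(Br)c(OCOC)c1CC=C(C)C | intermediate
10 | [2,4-bis(methoxymethoxy)-3-(3-methylbut-2-enyl)-6-(trimethylsilyloxy)phenyl]lithium | COCOc1cc(O[Si](C)(C)C)c([Li])c(OCOC)c1CC=C(C)C | intermediate
11 | lithium 3,5-bis(methoxymethoxy)-4-(3-methylbut-2-enyl)-2-(trimethylsilyl)phenoxide | COCOc1cc([O-])c([Si](C)(C)C)c(OCOC)c1CC=C(C)C.[Li+] | intermediate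
12 | 3,5-bis(methoxymethoxy)-4-(3-methylbut-2-enyl)-2-(trimethylsilyl)phenyl trifluoromethanesulfonate | C[Si](C)(C)c1c(OS(=O)(=O)C(F)(F)F)cc(OCOC)c(CC=C(C)C)c1OCOC | intermediate
13 | acetic acid | CC(=O)O | starting material
14 | 1,2-didehydro-3,5-bis(methoxymethoxy)-4-(3-methylbut-2-enyl)benzene (aryne) | COCOC1=CC#CC(OCOC)=C1CC=C(C)C | intermediate
15 | cesium 6-acetoxy-2,4-bis(methoxymethoxy)-3-(3-methylbut-2-enyl)benzen-1-ide | CC(=O)Oc1cc(OCOC)c(CC=C(C)C)c(OCOC)[c-]1.[Cs+] | intermediate
16 | cesium 4,6-bis(methoxymethoxy)-2-methyl-5-(3-methylbut-2-enyl)-2H-benzoxet-2-olate (four-membered ring C-O-C(aryl)-C(aryl)) | CC1([O-])Oc2cc(OCOC)c(CC=C(C)C)c(OCOC)c12.[Cs+] | intermediate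
17 | 2-hydroxy-4,6-bis(methoxymethoxy)-5-(3-methylbut-2-enyl)acetophenone | CC(=O)c1c(O)cc(OCOC)c(CC=C(C)C)c1OCOC | intermediate
18 | 1-[2,4,6-trihydroxy-3-(3-methylbut-2-enyl)phenyl]ethanone | CC(=O)c1c(O)cc(O)c(CC=C(C)C)c1O | intermediate
19 | 3-pentanone | CCC(=O)CC | starting material
20 | trimethyl(pent-2-en-3-yloxy)silane (mixture of double-bond isomers) | CC=C(CC)O[Si](C)(C)C | intermediate
21 | malonyl dichloride | O=C(Cl)CC(=O)Cl | starting material
22 | 6-ethyl-4-hydroxy-5-methyl-2H-pyran-2-one | CCc1oc(=O)cc(O)c1C | intermediate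
23 | Eschenmoser's salt (N,N-dimethylmethyleneiminium iodide) | C=[N+](C)C.[I-] | starting material
24 | 3-[(dimethylamino)methyl]-6-ethyl-4-hydroxy-5-methyl-2H-pyran-2-one hydroiodide | CCc1oc(=O)c(C[NH+](C)C)c(O)c1C.[I-] | intermediate
25 | 6-ethyl-5-methyl-3-methylidene-2H-pyran-2,4(3H)-dione | CCC1=C(C)C(=O)C(=C)C(=O)O1 | intermediate
26 | arzanol | CCc1oc(=O)c(Cc2c(O)c(CC=C(C)C)c(O)c(C(C)=O)c2O)c(O)c1C | target

**Step count**

Total: 11 steps. Longest linear sequence: 9 steps (steps 1 to 8, then step 11); steps 9 and 10 form the pyrone branch.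

**Steps most likely to fail**

1. Step 7 (aryne/acetic acid insertion). Proton transfer to the aryl anion may outrun the O-to-C acyl shift and give only net O-H addition. Acetate may also add to the aryne with the reverse orientation, or fluoride/acetate may cleave the S-O bond of the triflate before the aryne forms. The fallback sets out from 8 and comes back at 18. The phenol of 8 would be capped as a third MOM ether (MOMCl, iPr2NEt, CH2Cl2) to give 2-bromo-1,3,5-tris(methoxymethoxy)-4-(3-methylbut-2-enyl)benzene F1. Bromine-lithium exchange (n-BuLi, THF, -78 °C) should give [2,4,6-tris(methoxymethoxy)-3-(3-methylbut-2-enyl)phenyl]lithium F2. Acylation of F2 with N-methoxy-N-methylacetamide should give 1-[2,4,6-tris(methoxymethoxy)-3-(3-methylbut-2-enyl)phenyl]ethanone F3. HCl in MeOH at rt would then remove all three MOM groups to give 18.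

2. Step 5 (ortho-bromination). The brominating agent may attack the prenyl double bond, or bromination may occur at both ortho positions. The fallback sets out from 7 and comes back at 12, replacing electrophilic halogenation by carbamate-directed ortho-metalation. Phenol 7 and isopropyl isocyanate (Et3N, CH2Cl2) should give 3,5-bis(methoxymethoxy)-4-(3-methylbut-2-enyl)phenyl N-isopropylcarbamate F4. After transient N-silylation (TMSOTf, TMEDA, Et2O), ortho-lithiation (n-BuLi, TMEDA, -78 °C) and a TMSCl quench, aqueous work-up should give 3,5-bis(methoxymethoxy)-4-(3-methylbut-2-enyl)-2-(trimethylsilyl)phenyl N-isopropylcarbamate F5. DBU and Et2NH in MeCN at 40 °C would cleave the carbamate to 3,5-bis(methoxymethoxy)-4-(3-methylbut-2-enyl)-2-(trimethylsilyl)phenol F6, which is triflated in the same flask with PhNTf2 to give 12.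

3. Step 11 (methylene bridging). Enedione 25 may be captured by a second molecule of pyrone to give the symmetrical dimer, or may oligomerize before the arene adds. The fallback sets out from 18 (with 22 and 23) and comes back at 26, with the electrophile generated on the arene instead of the pyrone. Aminomethylation of 18 at C1' with 23 (CH2Cl2, rt, NaHCO3 work-up) should give 1-[3-[(dimethylamino)methyl]-2,4,6-trihydroxy-5-(3-methylbut-2-enyl)phenyl]ethanone F7. Heating F7 with 22 in dioxane at 90 °C should expel dimethylamine to give the ortho-quinone methide 4-acetyl-3,5-dihydroxy-6-methylidene-2-(3-methylbut-2-enyl)cyclohexa-2,4-dien-1-one F8, to which C3 of the pyrone adds in conjugate fashion to give 26.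

**Further compounds**

F1 | step 7 | 2-bromo-1,3,5-tris(methoxymethoxy)-4-(3-methylbut-2-enyl)benzene | COCOc1cc(OCOC)c(Br)c(OCOC)c1CC=C(C)C
F2 | step 7 | [2,4,6-tris(methoxymethoxy)-3-(3-methylbut-2-enyl)phenyl]lithium | [Li]c1c(OCOC)cc(OCOC)c(CC=C(C)C)c1OCOC
F3 | step 7 | 1-[2,4,6-tris(methoxymethoxy)-3-(3-methylbut-2-enyl)phenyl]ethanone | CC(=O)c1c(OCOC)cc(OCOC)c(CC=C(C)C)c1OCOC
F4 | step 5 | 3,5-bis(methoxymethoxy)-4-(3-methylbut-2-enyl)phenyl N-isopropylcarbamate | COCOc1cc(OC(=O)NC(C)C)cc(OCOC)c1CC=C(C)C
F5 | step 5 | 3,5-bis(methoxymethoxy)-4-(3-methylbut-2-enyl)-2-(trimethylsilyl)phenyl N-isopropylcarbamate | COCOc1cc(OC(=O)NC(C)C)c([Si](C)(C)C)c(OCOC)c1CC=C(C)C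
F6 | step 5 | 3,5-bis(methoxymethoxy)-4-(3-methylbut-2-enyl)-2-(trimethylsilyl)phenol | COCOc1cc(O)c([Si](C)(C)C)c(OCOC)c1CC=C(C)C
F7 | step 11 | 1-[3-[(dimethylamino)methyl]-2,4,6-trihydroxy-5-(3-methylbut-2-enyl)phenyl]ethanone | CC(=O)c1c(O)c(CN(C)C)c(O)c(CC=C(C)C)c1O
F8 | step 11 | 4-acetyl-3,5-dihydroxy-6-methylidene-2-(3-methylbut-2-enyl)cyclohexa-2,4-dien-1-one | CC(=O)C1=C(O)C(=C)C(=O)C(CC=C(C)C)=C1O
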